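**Plan**

- Feature: with the oxolane numbered O1, C2, C3 (guaiacylmethyl), C4 (carbinol-bearing), C5, carbon C4 holds two oxygenated one-carbon arms, ring C5 and the exocyclic carbinol carbon. These are read as the two CH2–O arms of an oxetane whose C3 is C4, opened by the hydroxyl on C2.
- Retrosynthetic cuts, in order: both aryl O–Si bonds; the carbinol C–aryl bond (back to the C4 hydroxymethyl group and a syringyl boronate); O1–C5 (back to an oxetanyl propanol); C3–CH2Ar (back to an oxetan-3-ylacetyl imide and a vanillyl bromide).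
- Forward order: the chain is joined by auxiliary alkylation, the oxolane (the only ring made) closes by cobalt-catalysed oxetane opening, the hydroxymethyl group is converted into the aryl carbinol by lithiation–borylation–oxidation, and the phenols are freed last.
- Stereochemistry: C3 comes from alkylation of the (R)-4-benzyl-oxazolidinone enolate; C4 from the catalyst-controlled choice between the diastereotopic oxetane CH2 groups (trans to C3); the (S)-carbinol from (+)-sparteine-directed deprotonation, borylation with retention and 1,2-aryl shift with inversion.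

Key step: step 9

Assumption: the (R,R)-antipode of the salen ligand is taken as the one matched to the (R)-centre beside the oxetane; if the sense proved opposite, the (S,S)-antipode would be used with no other change, the substrate's own bias towards the trans ring pointing the same way.

**Route**

Step 1
Reactants: 1 ethyl 2-(oxetan-3-ylidene)acetate
Product: 2 ethyl 2-(oxetan-3-yl)acetate
Conditions: H2 (1 atm), Pd/C (10 wt%), EtOAc, rt
Reagents that add atoms: none
Why: Heterogeneous catalytic hydrogenation saturates the conjugated exocyclic alkene, and the oxetane C–O bonds are not hydrogenolysed under neutral conditions.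

Step 2
Reactants: 2 ethyl 2-(oxetan-3-yl)acetate
Product: 3 lithium 2-(oxetan-3-yl)acetate
Conditions: LiOH·H2O (1.0 equiv), THF/H2O, 0 °C → rt; evaporation, toluene azeotrope
Reagents that add atoms: lithium hydroxide, [Li+].[OH-]
Why: Ester saponification leaves the base-stable oxetane untouched, and the product is kept as its lithium salt because a free oxetanyl carboxylic acid can open its own ring to a lactone.

Step 3
Reactants: 3 lithium 2-(oxetan-3-yl)acetate; 4 (R)-4-benzyl-2-oxazolidinone
Product: 6 (R)-4-benzyl-3-[2-(oxetan-3-yl)acetyl]oxazolidin-2-one, via mixed pivalic anhydride 5 (not isolated)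
Conditions: PivCl, THF, −20 → 0 °C; then 4, LiCl, Et3N, 0 °C → rt
Reagents that add atoms: none
Why: N-acylation by the mixed-anhydride method, in which the carboxylate and pivaloyl chloride give anhydride 5 without liberating acid and the LiCl/Et3N-activated oxazolidinone attacks its less hindered oxetanylacetyl carbonyl.

Step 4
Reactants: 7 vanillin
Product: 8 3-methoxy-4-(triisopropylsilyloxy)benzaldehyde
Conditions: TIPSCl, imidazole, DMF, rt
Reagents that add atoms: triisopropylsilyl chloride, CC(C)[Si](Cl)(C(C)C)C(C)C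
Why: Imidazole-promoted silylation of the phenol installs a bulky silyl ether that should withstand the later enolate, borohydride, Lewis-acid and organolithium steps and shield the adjacent ring position from lithiation.

Step 5
Reactants: 8 3-methoxy-4-(triisopropylsilyloxy)benzaldehyde
Product: 9 [3-methoxy-4-(triisopropylsilyloxy)phenyl]methanol
Conditions: NaBH4, MeOH, 0 °C
Reagents that add atoms: none
Why: Borohydride reduction of the aryl aldehyde gives the benzylic alcohol, and the aryl silyl ether is stable in cold methanol.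

Step 6
Reactants: 9 [3-methoxy-4-(triisopropylsilyloxy)phenyl]methanol
Product: 10 4-(bromomethyl)-2-methoxy-1-(triisopropylsilyloxy)benzene
Conditions: PBr3 (0.4 equiv), Et2O, 0 °C; cold NaHCO3 wash, used crude at once
Reagents that add atoms: phosphorus tribromide, BrP(Br)Br
Why: The benzylic alcohol is activated as a bromophosphite and displaced by bromide (SN2), and the easily ionised electron-rich bromide is therefore not stored or chromatographed.

Step 7
Reactants: 6 (R)-4-benzyl-3-[2-(oxetan-3-yl)acetyl]oxazolidin-2-one; 10 4-(bromomethyl)-2-methoxy-1-(triisopropylsilyloxy)benzene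
Product: 12 (R)-4-benzyl-3-[(2R)-3-[3-methoxy-4-(triisopropylsilyloxy)phenyl]-2-(oxetan-3-yl)propanoyl]oxazolidin-2-one, via sodium enolate 11 (not isolated)
Conditions: NaN(SiMe3)2, THF, −78 °C; then 10, −78 → −40 °C
Reagents that add atoms: none
Why: Evans alkylation, in which the chelated (Z)-enolate 11 is attacked by the benzylic bromide on the face away from the oxazolidinone benzyl group, setting the (R)-centre that becomes C3, while the oxetane oxygen sits gamma to the enolate carbon and cannot be lost by beta-elimination.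

Step 8
Reactants: 12 (R)-4-benzyl-3-[(2R)-3-[3-methoxy-4-(triisopropylsilyloxy)phenyl]-2-(oxetan-3-yl)propanoyl]oxazolidin-2-one
Product: 13 (2R)-3-[3-methoxy-4-(triisopropylsilyloxy)phenyl]-2-(oxetan-3-yl)propan-1-ol
Conditions: LiBH4, H2O (1.1 equiv), Et2O, 0 °C
Reagents that add atoms: none
Why: Reductive cleavage of the N-acyl oxazolidinone by hydride attack at the exocyclic carbonyl releases the primary alcohol without touching the alpha-stereocentre, the oxetane or the silyl ether, and the auxiliary is recovered.

Step 9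
Reactants: 13 (2R)-3-[3-methoxy-4-(triisopropylsilyloxy)phenyl]-2-(oxetan-3-yl)propan-1-ol
Product: 14 [(3S,4R)-4-[[3-methoxy-4-(triisopropylsilyloxy)phenyl]methyl]oxolan-3-yl]methanol (trans)
Conditions: (R,R)-(salen)Co(OTf) (2 mol%; trivalent cobalt; salen = N,N'-bis(3,5-di-tert-butylsalicylidene)-1,2-cyclohexanediamine dianion), MeCN, 23 °C
Reagents that add atoms: none
Why: The cationic trivalent cobalt centre binds the oxetane oxygen as a Lewis acid and the pendant primary hydroxyl attacks one oxetane CH2 in an SN2 manner, so that the hydroxyl oxygen becomes O1 and the former oxetane oxygen ends as the hydroxymethyl group on C4. The closest known reaction type is the (salen)Co-catalysed desymmetrising intramolecular opening of 3-substituted oxetanes by tethered alcohols to (oxolan-3-yl)methanols. The oxolane closes in a 5-exo-tet mode, driven by release of the four-ring strain. The new stereocentre, the former oxetane C3, arises from the choice between the two diastereotopic oxetane methylenes; this choice is made by the chiral salen ligand and reinforced by the substrate, because the transition state leading to the trans ring keeps the arylmethyl group away from the departing CH2O–Co arm. The step needs diastereotopic-group selectivity and ring closure in preference to intermolecular opening; the first is secured by matching the catalyst antipode to the (R)-centre next to the oxetane, the second by the 1,4-relationship of the hydroxyl oxygen and the oxetane carbon, which makes the five-membered transition state readily accessible.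

Step 10
Reactants: 14 [(3S,4R)-4-[[3-methoxy-4-(triisopropylsilyloxy)phenyl]methyl]oxolan-3-yl]methanol
Product: 15 [(3R,4R)-4-[[3-methoxy-4-(triisopropylsilyloxy)phenyl]methyl]oxolan-3-yl]methyl N,N-diisopropylcarbamate
Conditions: iPr2NCOCl, Et3N, CH2Cl2, reflux
Reagents that add atoms: N,N-diisopropylcarbamoyl chloride, CC(C)N(C(C)C)C(Cl)=O
Why: O-carbamoylation of the primary alcohol gives the hindered carbamate that directs and stabilises the later alpha-lithiation through a complex-induced proximity effect.

Step 11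
Reactants: 16 4-bromo-2,6-dimethoxyphenol
Product: 17 (4-bromo-2,6-dimethoxyphenoxy)triisopropylsilane
Conditions: TIPSOTf, 2,6-lutidine, CH2Cl2, 0 °C → rt
Reagents that add atoms: triisopropylsilyl trifluoromethanesulfonate, CC(C)[Si](OS(=O)(=O)C(F)(F)F)(C(C)C)C(C)C
Why: The doubly ortho-substituted phenol is silylated with the more electrophilic silyl triflate and a non-nucleophilic base, and using the same silyl group as on the other ring allows one final deprotection.

Step 12
Reactants: 17 (4-bromo-2,6-dimethoxyphenoxy)triisopropylsilane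
Product: 18 2-[3,5-dimethoxy-4-(triisopropylsilyloxy)phenyl]-4,4,5,5-tetramethyl-1,3,2-dioxaborolane
Conditions: B2pin2, Pd(dppf)Cl2 (3 mol%), KOAc, 1,4-dioxane, 90 °C
Reagents that add atoms: bis(pinacolato)diboron, CC1(C)OB(OC1(C)C)B1OC(C)(C)C(C)(C)O1
Why: Miyaura borylation proceeds by oxidative addition of the unhindered aryl bromide to zerovalent palladium, acetate-assisted transmetallation with the diboron and reductive elimination, and the weak base leaves the aryl silyl ether intact.

Step 13
Reactants: 15 [(3R,4R)-4-[[3-methoxy-4-(triisopropylsilyloxy)phenyl]methyl]oxolan-3-yl]methyl N,N-diisopropylcarbamate; 18 2-[3,5-dimethoxy-4-(triisopropylsilyloxy)phenyl]-4,4,5,5-tetramethyl-1,3,2-dioxaborolane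
Product: 22 (S)-[3,5-dimethoxy-4-(triisopropylsilyloxy)phenyl][(3R,4R)-4-[[3-methoxy-4-(triisopropylsilyloxy)phenyl]methyl]oxolan-3-yl]methanol, via lithiated carbamate 19 (not isolated), via boronate complex 20 (not isolated), via benzylic boronic ester 21 (not isolated)
Conditions: sec-BuLi, (+)-sparteine, Et2O, −78 °C; then 18, −78 °C; MgBr2·OEt2, then reflux; then NaOH (2 M aq.), H2O2 (30% aq.), THF, 0 °C → rt
Reagents that add atoms: hydrogen peroxide, OO
Why: Sparteine-mediated asymmetric alpha-lithiation of the primary carbamate followed by a Matteson-type 1,2-metallate rearrangement, in which sec-BuLi/(+)-sparteine removes the pro-R proton to give the configurationally stable (R)-organolithium 19, boronate 18 is bound with retention to give 20, MgBr2 assists anti-periplanar migration of the electron-rich aryl group with inversion and loss of the carbamate to give 21, and C–B oxidation with retention sets the (S)-carbinol under reagent control.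

Step 14
Reactants: 22 (S)-[3,5-dimethoxy-4-(triisopropylsilyloxy)phenyl][(3R,4R)-4-[[3-methoxy-4-(triisopropylsilyloxy)phenyl]methyl]oxolan-3-yl]methanol
Product: 23 4-[(S)-hydroxy[(3R,4R)-4-[(4-hydroxy-3-methoxyphenyl)methyl]oxolan-3-yl]methyl]-2,6-dimethoxyphenol
Conditions: TBAF (2.2 equiv), AcOH (2.2 equiv), THF, 0 °C
Reagents that add atoms: none
Why: Fluoride cleaves both aryl silyl ethers through Si–F bond formation, and the acetic acid buffer keeps the phenols protonated so that the para-hydroxybenzylic carbinol is not epimerised or eliminated through a quinone methide.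

**Compound list**

1 | ethyl 2-(oxetan-3-ylidene)acetate | CCOC(=O)C=C1COC1 | starting material
2 | ethyl 2-(oxetan-3-yl)acetate | CCOC(=O)CC1COC1 | intermediate
3 | lithium 2-(oxetan-3-yl)acetate | [Li+].[O-]C(=O)CC1COC1 | intermediate
4 | (R)-4-benzyl-2-oxazolidinone | O=C1N[C@H](Cc2ccccc2)CO1 | starting material
5 | 2-(oxetan-3-yl)acetic pivalic anhydride (formed in the flask, not isolated) | CC(C)(C)C(=O)OC(=O)CC1COC1 | intermediate
6 | (R)-4-benzyl-3-[2-(oxetan-3-yl)acetyl]oxazolidin-2-one | O=C(CC1COC1)N1[C@H](Cc2ccccc2)COC1=O | intermediate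
7 | vanillin | COc1cc(C=O)ccc1O | starting material
8 | 3-methoxy-4-(triisopropylsilyloxy)benzaldehyde | COc1cc(C=O)ccc1O[Si](C(C)C)(C(C)C)C(C)C | intermediate
9 | [3-methoxy-4-(triisopropylsilyloxy)phenyl]methanol | COc1cc(CO)ccc1O[Si](C(C)C)(C(C)C)C(C)C | intermediate
10 | 4-(bromomethyl)-2-methoxy-1-(triisopropylsilyloxy)benzene | COc1cc(CBr)ccc1O[Si](C(C)C)(C(C)C)C(C)C | intermediate
11 | sodium (Z)-1-[(4R)-4-benzyl-2-oxooxazolidin-3-yl]-2-(oxetan-3-yl)ethen-1-olate (formed in the flask, not isolated) | [Na+].[O-]/C(=C\C1COC1)N1[C@H](Cc2ccccc2)COC1=O | intermediate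
12 | (R)-4-benzyl-3-[(2R)-3-[3-methoxy-4-(triisopropylsilyloxy)phenyl]-2-(oxetan-3-yl)propanoyl]oxazolidin-2-one | COc1cc(C[C@H](C2COC2)C(=O)N2[C@H](Cc3ccccc3)COC2=O)ccc1O[Si](C(C)C)(C(C)C)C(C)C | intermediate
13 | (2R)-3-[3-methoxy-4-(triisopropylsilyloxy)phenyl]-2-(oxetan-3-yl)propan-1-ol | COc1cc(C[C@H](C2COC2)CO)ccc1O[Si](C(C)C)(C(C)C)C(C)C | intermediate
14 | [(3S,4R)-4-[[3-methoxy-4-(triisopropylsilyloxy)phenyl]methyl]oxolan-3-yl]methanol (trans) | COc1cc(C[C@H]2COC[C@@H]2CO)ccc1O[Si](C(C)C)(C(C)C)C(C)C | intermediate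
15 | [(3R,4R)-4-[[3-methoxy-4-(triisopropylsilyloxy)phenyl]methyl]oxolan-3-yl]methyl N,N-diisopropylcarbamate | COc1cc(C[C@H]2COC[C@@H]2COC(=O)N(C(C)C)C(C)C)ccc1O[Si](C(C)C)(C(C)C)C(C)C | intermediate
16 | 4-bromo-2,6-dimethoxyphenol | COc1cc(Br)cc(OC)c1O | starting material
17 | (4-bromo-2,6-dimethoxyphenoxy)triisopropylsilane | COc1cc(Br)cc(OC)c1O[Si](C(C)C)(C(C)C)C(C)C | intermediate
18 | 2-[3,5-dimethoxy-4-(triisopropylsilyloxy)phenyl]-4,4,5,5-tetramethyl-1,3,2-dioxaborolane | COc1cc(B2OC(C)(C)C(C)(C)O2)cc(OC)c1O[Si](C(C)C)(C(C)C)C(C)C | intermediate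
19 | (R)-[(N,N-diisopropylcarbamoyl)oxy][(3R,4R)-4-[[3-methoxy-4-(triisopropylsilyloxy)phenyl]methyl]oxolan-3-yl]methyllithium, (+)-sparteine complex (not isolated) | COc1cc(C[C@H]2COC[C@@H]2[C@H](OC(=O)N(C(C)C)C(C)C)[Li])ccc1O[Si](C(C)C)(C(C)C)C(C)C | intermediate
20 | lithium pinacolato boronate complex carrying the syringyl aryl group and the (R)-alpha-carbamoyloxy alkyl group (not isolated) | [Li+].COc1cc(C[C@H]2COC[C@@H]2[C@H](OC(=O)N(C(C)C)C(C)C)[B-]2(c3cc(OC)c(O[Si](C(C)C)(C(C)C)C(C)C)c(OC)c3)OC(C)(C)C(C)(C)O2)ccc1O[Si](C(C)C)(C(C)C)C(C)C | intermediate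
21 | 2-[(S)-[3,5-dimethoxy-4-(triisopropylsilyloxy)phenyl][(3R,4R)-4-[[3-methoxy-4-(triisopropylsilyloxy)phenyl]methyl]oxolan-3-yl]methyl]-4,4,5,5-tetramethyl-1,3,2-dioxaborolane (not isolated) | COc1cc(C[C@H]2COC[C@@H]2[C@H](B2OC(C)(C)C(C)(C)O2)c2cc(OC)c(O[Si](C(C)C)(C(C)C)C(C)C)c(OC)c2)ccc1O[Si](C(C)C)(C(C)C)C(C)C | intermediate
22 | (S)-[3,5-dimethoxy-4-(triisopropylsilyloxy)phenyl][(3R,4R)-4-[[3-methoxy-4-(triisopropylsilyloxy)phenyl]methyl]oxolan-3-yl]methanol | COc1cc(C[C@H]2COC[C@@H]2[C@H](O)c2cc(OC)c(O[Si](C(C)C)(C(C)C)C(C)C)c(OC)c2)ccc1O[Si](C(C)C)(C(C)C)C(C)C | intermediate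
23 | 4-[(S)-hydroxy[(3R,4R)-4-[(4-hydroxy-3-methoxyphenyl)methyl]oxolan-3-yl]methyl]-2,6-dimethoxyphenol | COc1cc(C[C@H]2COC[C@@H]2[C@H](O)c2cc(OC)c(O)c(OC)c2)ccc1O | target

**Count**

Total steps: 14. Longest linear sequence: 9 steps (steps 1, 2, 3, 7, 8, 9, 10, 13, 14; the vanillin branch through steps 4, 5, 6 is equally long).

**Steps most likely to fail**

1. Step 13. The deprotonation may be slow or poorly face-selective if the (+)-sparteine complex is mismatched with the adjacent ring stereocentre, and the boronate complex may dissociate before the aryl group migrates. Fallback from 14, returning at 22: Dess–Martin oxidation of 14 should give (3R,4R)-4-[[3-methoxy-4-(triisopropylsilyloxy)phenyl]methyl]oxolane-3-carbaldehyde F1. Bromine–lithium exchange on 17 with n-BuLi in THF at −78 °C gives [3,5-dimethoxy-4-(triisopropylsilyloxy)phenyl]lithium F2, which adds to F1 to give the diaryl carbinol as a mixture of carbinol epimers F3. A second Dess–Martin oxidation gives [3,5-dimethoxy-4-(triisopropylsilyloxy)phenyl][(3R,4R)-4-[[3-methoxy-4-(triisopropylsilyloxy)phenyl]methyl]oxolan-3-yl]methanone F4. Corey–Bakshi–Shibata reduction with BH3·SMe2 and the (R)-2-methyl oxazaborolidine, the aryl group acting as the large substituent, should then deliver 22.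

2. Step 9. Discrimination between the two diastereotopic oxetane methylenes may be insufficient, so that cis ring closure accompanies trans. Fallback from 13, returning at 14: the ring is closed without stereocontrol using catalytic BF3·OEt2 in CH2Cl2, giving [(4R)-4-[[3-methoxy-4-(triisopropylsilyloxy)phenyl]methyl]oxolan-3-yl]methanol as a mixture of C3 epimers F5. Dess–Martin oxidation gives the corresponding aldehyde as a mixture of C3 epimers F6. Equilibration with DBU in CH2Cl2 should move the epimerisable formyl-bearing carbon to the thermodynamically preferred trans aldehyde, (3R,4R)-4-[[3-methoxy-4-(triisopropylsilyloxy)phenyl]methyl]oxolane-3-carbaldehyde F1, the auxiliary-derived centre being untouched. NaBH4 in MeOH then gives 14, so C4 is set under thermodynamic instead of catalyst control.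

3. Step 7. Ionisation and self-condensation of the electron-rich silyloxybenzyl bromide may outpace C-alkylation of the hindered, beta-branched enolate. Fallback from 6, returning at 12: the sodium enolate 11 is alkylated with the shelf-stable, commercial 4-(benzyloxy)-3-methoxybenzyl bromide to give (R)-4-benzyl-3-[(2R)-3-(4-benzyloxy-3-methoxyphenyl)-2-(oxetan-3-yl)propanoyl]oxazolidin-2-one F7. Hydrogenolysis (H2, Pd/C, EtOAc) frees the phenol, (R)-4-benzyl-3-[(2R)-3-(4-hydroxy-3-methoxyphenyl)-2-(oxetan-3-yl)propanoyl]oxazolidin-2-one F8, and TIPSCl/imidazole in DMF gives 12.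

**Further compounds**

F1 | step 13 | (3R,4R)-4-[[3-methoxy-4-(triisopropylsilyloxy)phenyl]methyl]oxolane-3-carbaldehyde | COc1cc(C[C@H]2COC[C@@H]2C=O)ccc1O[Si](C(C)C)(C(C)C)C(C)C
F2 | step 13 | [3,5-dimethoxy-4-(triisopropylsilyloxy)phenyl]lithium | COc1cc([Li])cc(OC)c1O[Si](C(C)C)(C(C)C)C(C)C
F3 | step 13 | [3,5-dimethoxy-4-(triisopropylsilyloxy)phenyl][(3R,4R)-4-[[3-methoxy-4-(triisopropylsilyloxy)phenyl]methyl]oxolan-3-yl]methanol, mixture of carbinol epimers | COc1cc(C[C@H]2COC[C@@H]2C(O)c2cc(OC)c(O[Si](C(C)C)(C(C)C)C(C)C)c(OC)c2)ccc1O[Si](C(C)C)(C(C)C)C(C)C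
F4 | step 13 | [3,5-dimethoxy-4-(triisopropylsilyloxy)phenyl][(3R,4R)-4-[[3-methoxy-4-(triisopropylsilyloxy)phenyl]methyl]oxolan-3-yl]methanone | COc1cc(C[C@H]2COC[C@@H]2C(=O)c2cc(OC)c(O[Si](C(C)C)(C(C)C)C(C)C)c(OC)c2)ccc1O[Si](C(C)C)(C(C)C)C(C)C
F5 | step 9 | [(4R)-4-[[3-methoxy-4-(triisopropylsilyloxy)phenyl]methyl]oxolan-3-yl]methanol, mixture of C3 epimers | COc1cc(C[C@H]2COCC2CO)ccc1O[Si](C(C)C)(C(C)C)C(C)C
F6 | step 9 | (4R)-4-[[3-methoxy-4-(triisopropylsilyloxy)phenyl]methyl]oxolane-3-carbaldehyde, mixture of C3 epimers | COc1cc(C[C@H]2COCC2C=O)ccc1O[Si](C(C)C)(C(C)C)C(C)C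
F7 | step 7 | (R)-4-benzyl-3-[(2R)-3-(4-benzyloxy-3-methoxyphenyl)-2-(oxetan-3-yl)propanoyl]oxazolidin-2-one | COc1cc(C[C@H](C2COC2)C(=O)N2[C@H](Cc3ccccc3)COC2=O)ccc1OCc1ccccc1
F8 | step 7 | (R)-4-benzyl-3-[(2R)-3-(4-hydroxy-3-methoxyphenyl)-2-(oxetan-3-yl)propanoyl]oxazolidin-2-one | COc1cc(C[C@H](C2COC2)C(=O)N2[C@H](Cc3ccccc3)COC2=O)ccc1O
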